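The trap in this flask was to ask how fast the enzyme turns over, when the second substrate has a half-life of 0.28 h by step 6 alone, short against the 8.0 h of the run.

    starting material + free enzyme ⇌ first complex (K1 = 16 L mol⁻¹, k1 = 1800 L mol⁻¹ s⁻¹)
    first complex → loaded enzyme + first product (k2 = 4.1 s⁻¹)
    second substrate + loaded enzyme ⇌ second complex (K3 = 38 L mol⁻¹, k3 = 440 L mol⁻¹ s⁻¹)
    second complex → free enzyme + target (k4 = 7.3 s⁻¹)
    second substrate + first product ⇌ idle adduct, settled at all times (K5 = 29 L mol⁻¹)
    second substrate → decomposed reagent (k6 = 6.9 × 10⁻⁴ s⁻¹)

starting material 0.20 M; second substrate 0.220 M; free enzyme 20 µM; time 8.0 h

- part of the starting material that has reacted at 8.0 h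
- share of free second substrate in free second substrate and idle adduct together, at 8.0 h

- amounts and yields of first product count idle adduct too
- run time (flask): 8.0 h

So I divided the rate of decomposition by the rate of turnover and let time drop out. From the rate constants I took the specificity constants of the two half-reactions, 63.3 L mol⁻¹ s⁻¹ for starting material and 170 L mol⁻¹ s⁻¹ for second substrate. I also took a cycle time of 0.460 s at the starting charge, to which each turnover adds one over the second constant times free reagent. Decomposed reagent per target, a selectivity factor, then came to 0.203 plus a diversion coefficient of 15.9 L mol⁻¹, the decomposed reagent made per target made for each mole per litre of free second substrate, times the free reagent; the coefficient is the slope of that selectivity factor against free reagent, equal to the decomposition rate constant times the cycle time over the enzyme charge.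

I then turned the settings by hand. Time should add nothing once the reagent is gone, given that half-life. More enzyme lowers the coefficient, so it should raise the target. The reagent charge enters through a logarithm, so more of it should pay less than in proportion: the target made is the natural logarithm of one plus coefficient times charge over one plus 0.203, divided by the coefficient, which gave 0.0858 M. Starting material enters the cycle by 0.0790 s, less than the 0.381 s of the chemical steps, so more of it should leave a smaller part reacted. I committed to 42.9% reacted, as a low figure, since I ignored the idle adduct although the balance constant times that first product is 2.49, and to a free share of 28.7%.

The forecast gave 46%, above mine, and 27%, below mine, holding that “it runs out well before 8 h”.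

The flask gave 48.2% and 26.4%, with second substrate at 0% of its charge, and ten times the time gave 48.2%. For the neighbouring flask with 5.0 × 10⁻⁶ M of free enzyme, the coefficient rose to 63.5 L mol⁻¹ and the constant term to 0.811, so I reckoned 0.0341 M of target, which is 17.1% reacted and a free share of 50.3%; that neighbouring flask gave 18.6% and 48.1%.

The rate constants were set for the occasion; the run is a simulation.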